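7.60 min: hold that number, τ, the time the slow feed in eta takes to bring as much partner as there is starting material in the flask.

| flask | starting material | partner | temperature | remark | time |
|---|---|---|---|---|---|
| maple | 17 mM | 17.9 mM | 75 °C | run made earlier |  |
| ash | 11 mM | 17.9 mM | 90 °C | run made earlier |  |
| cedar | 26 mM | 17.9 mM | 75 °C | run made earlier |  |
| alder | 17 mM | 27 mM | 90 °C | run made earlier |  |
| eta | 17 mM | 17.9 mM (fed, over 8.0 min) | 90 °C | all else is in the flask from the start; the feed brings no volume worth counting | 10 min |
| gamma | 17 mM (fed, over 8.0 min) | 17.9 mM | 90 °C | all else is in the flask from the start; the feed brings no volume worth counting | 10 min |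
| delta | 17 mM (fed, over 2.0 min) | 17.9 mM | 90 °C | all else is in the flask from the start; the feed brings no volume worth counting | 10 min |
| theta | 17 mM (fed, over 8.0 min) | 17.9 mM |  | the addition at 70 °C, then warmed to 90 °C; the feed brings no volume worth counting | 10 min |
| zeta | 17 mM | 17.9 mM | 90 °C | everything together at the start | 10 min |

| run | time / min | side product / % | target / % |
|---|---|---|---|
| maple | 2.00 | 1.9 | 45.5 |
| maple | 5.00 | 2.3 | 76.9 |
| maple | 10.0 | 4.8 | 91.3 |
| maple | 15.0 | 3.0 | 96.3 |
| maple | 20.0 | 3.8 | 94.7 |
| ash | 1.33 | 1.9 | 78.6 |
| ash | 2.50 | 1.9 | 91.5 |
| ash | 4.00 | 2.6 | 96.4 |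
| ash | 5.00 | 2.2 | 98.5 |
| ash | 6.00 | 3.5 | 98.0 |
| cedar | 1.00 | 1.4 | 27.8 |
| cedar | 3.00 | 1.9 | 60.7 |
| cedar | 6.00 | 4.0 | 66.5 |
| cedar | 8.00 | 6.8 | 65.6 |
| cedar | 12.0 | 9.3 | 63.1 |
| alder | 1.33 | 0.8 | 79.0 |
| alder | 2.50 | 4.6 | 94.6 |
| alder | 4.00 | 3.0 | 95.3 |
| alder | 5.00 | 2.0 | 94.9 |
| alder | 6.00 | 5.7 | 98.6 |

(readings scatter by 1 percentage point)

- percentages count the starting material that a species holds: one side product counts as two
- what was read earlier has a scatter of 1 percentage point, one standard deviation

* the flask that comes out highest in amount of side product, in percent of the starting material charged; "all alike" if 1.5 percentage points covers them all (eta / gamma / delta / theta / zeta / all alike)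
* amount of side product at the end, in percent of the starting material charged, eta
* amount of side product at the end, in percent of the starting material charged, gamma
* amount of side product at the end, in percent of the starting material charged, delta
* amount of side product at the end, in percent of the starting material charged, theta
* amount of side product at the end, in percent of the starting material charged, zeta

Write s, p and y for the fractions of the charge held as starting material, target and side product. Read the loss of starting material from the first samples, taking s as what target and side product leave. Ash gives 1.23 min⁻¹ with 17.9 mM of partner and alder gives 1.20 min⁻¹ with 27 mM, so drop partner from the rate and take k = 1.22 min⁻¹ at 90 °C.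

Past 6.00 min, cedar gains 5.3 percentage points of side product and loses 3.4 points of target. Set the side rate to c·s·p, with c unknown.

With everything in at the start, target grows at k·s, so integrating side per target gives y = 0.5·c/k. Now feed partner. Starting material stays the limiting reagent of the charge, 17 mM against 17.9 mM of partner. But in eta its loss could start at 1.22 min⁻¹, while the feed brings partner at 0.132 min⁻¹ of the charge, so I let the feed set the pace: p climbs in a straight line and s is what p leaves. Integrate c·s·p over τ: y = c·τ/6.

The unknown c cancels. The ratio is k times τ over 3, here 3.08: call it the hold-up factor, side product with partner fed over side product with everything in at the start. Feed starting material instead and both rates still carry s, so reckon gamma, delta and theta level with zeta.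

Maple's last 3 readings average 3.87% and alder's 3.57%; take 3.72%.

Turn the question round. For "all alike", eta must stand within 1.5 points of that, which asks a factor below 1.40. Eta has 3.08, so I reckon eta at 11.4%.

The forecast names eta, with 10.5% there and 3.9% in each other flask, holding that “Feeding starting material therefore changes nothing”; my eta figure stands above its 10.5%.

    starting material + target → side product (k = 2.60 L mol⁻¹ min⁻¹, Ea = 81.0 kJ mol⁻¹)
    starting material ⇌ reactive form (K = 0.0150, k = 1.53 min⁻¹, Ea = 108 kJ mol⁻¹, ΔH = −90.0 kJ mol⁻¹)
    partner + reactive form → target (k = 34400 L mol⁻¹ min⁻¹, Ea = 39.0 kJ mol⁻¹)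
    (constants at 90 °C)

The flask gives eta highest: 11.2%, against 4.04% in gamma, 4.46% in delta, 3.77% in theta and 4.48% in zeta. Eta over zeta is 2.50, where the factor said 3.08. Carry the factor to the flask like eta with 72 mM of partner, 4.24 equiv. Its feed matches the charge in 1.89 min, so the factor is 0.766. Read a factor below one as one, which puts that flask at 3.72%. It gives 4.66% of side product, beside 95.3% of target.

The numbers in the tables come from a simulation from invented constants, noise included.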